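## The problem

Lignan numbering is used throughout: ring A is C1–C6 with C7, C8 and C9 attached; ring C is C1'–C6' with C7', C8' and C9' attached.

The target 19 joins a trimethoxybenzene (ring A, methoxy groups on C3, C4 and C5) through C1 and C2 to a seven-membered carbocycle (ring B: C1, C2, C1', C7', C8', C8, C7). C1' is also the 4-carbon of a 2,6-dimethoxycyclohexa-2,5-dienone (ring C), so ring B ends in a spiro quaternary carbon. Ring B carries three contiguous stereocentres, C7 (acetoxy, R), C8 (methyl, S) and C8' (methyl, R); C1' is not stereogenic because ring C is symmetric. The two methyl-bearing carbons have the relation of a trans-2,3-disubstituted butyrolactone, and the C7 oxygen is anti to the C8 branch. One absolute stereocentre at C8' can therefore relay C8 through a ring and C7 through an aldol transition state. The cross-conjugated dienone does not tolerate hydrides or strong nucleophiles, and acid turns it by aryl migration into a biaryl phenol, so it must be formed last. The benzylic acetate on the electron-rich ring A is open to ionisation, hydrogenolysis and hydride cleavage, so it must follow all reductions. Two features give leverage. Ring C is a dearomatised 4-alkyl-2,6-dimethoxyphenol, so the C2–C1' bond can come from oxidative para coupling onto ring A, whose two ortho carbons are equivalent. The chain C7–C8(C9)–C8'(C9')–C7' with an aryl group at each end is a 1,4-diaryl-2,3-dimethylbutane, and its methyl carbons C9 and C9' can be the carbonyl and acetal carbons of a 5-alkoxybutyrolactone assembled from three components.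

## Retrosynthesis

**C2–C1' (19 to 18).** Cutting the spiro bond between ring A and ring C returns ring C to a phenol and opens ring B, giving the acyclic phenol acetate 18. The neighbouring cut C1'–C7' would need a preformed biaryl and a carbon electrophile, and the cut C1–C7 would leave C7 as a ketone still to be reduced beside the dienone. The chosen cut leads to an ordinary diarylbutane and places the dienone in the final step. The forward reaction must oxidise the phenol by two electrons and let C2 of ring A attack the para carbon C1' before solvent or the benzylic C7' position intervenes. The C7 oxygen is carried as the acetate because a free hydroxyl there would close a six-membered spiro ether instead.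

**Oxygen substituents (18 to 15).** No skeletal bond is cut. The C7 acetate and the free phenol of 18 are traced through diacetate 17 and diol 16 to the bis-silyl ether 15. An ester cannot pass the hydride steps, and the phenol must be masked during the carbanion chemistry. A benzyl ether on the phenol was considered and set aside. Raney Ni can remove it, and its final hydrogenolysis would have to spare a benzylic acetate. With silicon on both oxygens one fluoride treatment frees both, and peracetylation followed by aminolysis of the more reactive aryl ester then tells them apart. The forward steps ask only for that ester selectivity.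

**Methyl groups C9 and C9' (15 to 12).** The C–H bonds of both methyls are traced to C–O bonds: 15 comes from dimesylate 14 and diol 13, and 13 from the trans lactone 12. The lactone carbonyl becomes C9 and the menthyloxy acetal carbon becomes C9'. Bringing in the methyls as such, by alkylation or methyl conjugate addition, would need separate stereocontrol for each. In the lactone, C8 and C8' sit in a five-membered ring where trans is the kinetic and the thermodynamic outcome. The forward reactions must reduce both carbons to the alcohol level with release of the auxiliary, and then replace both hydroxyls by hydrogen without forming a tetrahydrofuran.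

**C7' methylene and C7 ether (12 to 10).** The C7' methylene of 12 is traced to the dithiane carbon of 11, and the silyl ether of 11 to the carbinol 10. The dithiane is what made C7' a nucleophile; the silyl group protects the aldol product against retro-aldol cleavage and dehydration. The forward desulfurisation must spare the benzylic C7–O bond.

**C7'–C8' and C8–C7 (10 to 4, 5 and 6).** Both bonds that tie the bridge to its aryl termini are cut in one operation, giving dithiane 4, butenolide 5 and aldehyde 6. The polarities fit: C8' is the β-carbon of an unsaturated lactone, C8 becomes nucleophilic once C8' has been attacked (enolate 8), C7' is a masked acyl anion (7) and C7 is an aldehyde carbon. Cutting C8–C8' would mean coupling two arylpropane halves of unequal oxidation level. Cutting only C8–C7 is the same chemistry in two flasks. The simplification is large: 10 holds every carbon of rings A and C and of the bridge and three new stereocentres, while the components are two achiral aromatics and a butenolide with one controlling centre. The forward reaction must give 1,4-addition, attack anti to the menthyloxy group, a trans lactone and an anti aldol; the lithium aldolate 9 is quenched cold.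

**Dithiane (4 to 1 and 2).** The two C–S bonds and the O–Si bond are cut: 4 comes from phenol dithiane 3, and 3 from syringaldehyde 1 and propane-1,3-dithiol 2. The dithiane is formed on the free phenol so that the silyl ether does not meet the Lewis acid.

## Roads not taken

**Alternative 1:** The cut is C1'–C7'. A biaryl phenol A1 has ring A joined at C2 to the para carbon of the phenol, a C7 silyl ether and a primary mesylate at C7'. With Cs2CO3 in DMF its phenolate would alkylate itself through the para carbon to give the spirodienone silyl ether A2. The closure is basic and non-oxidising. No phenoxonium species arises, no quinone methide can form, and no acid is present to trigger aryl migration. In this respect it is better than the oxidative closure chosen here. Its weak points lie elsewhere. A seven-membered ring must form by attack of an ambident phenolate carbon on a β-branched primary sulfonate, with intermolecular O-alkylation as a competitor. The chain of A1 cannot come from the three-component lactone assembly, because C7' must end as an oxygenated carbon and ring A must carry an ortho coupling handle that would not survive desulfurisation. The three stereocentres would therefore need a longer, stepwise construction, followed by cross-coupling and a silyl-to-acetate exchange on the dienone. The chosen plan sets against the milder closure a one-flask assembly of skeleton and stereocentres and a final step that gives the target directly.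

**Alternative 2:** The cut is a one-carbon ring expansion. A racemic siloxycyclopropane A3, made from a spiro-tetralone that already holds rings A and C, would be opened by FeCl3 in DMF at the ring-fusion bond between the future C7 and C8'. Elimination with NaOAc would then give the achiral spiro benzocycloheptenone A4. The merit is that the spiro carbon is set in an easy six-membered closure and the seven-membered ring comes from a dependable expansion. For this target the cost is high. A4 has no stereocentre and lacks the C8 methyl, so C8', C8 and C7 must all be introduced afterwards by an enantioselective conjugate reduction, a diastereoselective methylation and a ketone reduction. Each of these meets two enones, and ring C is the more exposed one. The dienone would also have to survive enol silylation, cyclopropanation and a Lewis-acidic iron salt. The chosen plan fixes all three centres before ring C exists; the alternative only avoids a direct seven-membered closure, which has close analogy.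

**Alternative 3:** The cuts are C1–C7 and C2–C1', both at ring A. In a Catellani sequence (Pd(OAc)2, a triarylphosphine, norbornene, Cs2CO3) the aryl iodide A5 would be acylated at its free ortho carbon by the mixed anhydride A6. After CsF frees the phenolate, the aryl–palladium at C2 would arylate the phenol para carbon and give the spirodienone ketone A7. On paper this is the most convergent route: ring A enters as a simple iodoarene, two C–C bonds and the spiro centre form together, and only a small chiral acid is needed. In step economy it would beat the chosen plan if it worked. The risks are concentrated in that one step. A dearomatising arylation that closes a seven-membered ring has no close analogy. The C8 centre, α to the anhydride and then to an aryl ketone, is exposed to hot carbonate. C7 would still have to be set by reducing an aryl ketone beside the dienone, with unknown facial preference in ring B. The chosen plan sets against this a known reaction type in every step and a C7 centre fixed long before the dienone appears.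

Key step: step 3

Remark on the chemistry: butenolide 5 is taken as the purchasable crystalline 5R acetal derived from l-menthol, and the configuration at C7 is assumed to follow the closed chair aldol model discussed in step 3.

## Route

Step 1
Reactants: 1 syringaldehyde; 2 propane-1,3-dithiol
Product: 3 4-(1,3-dithian-2-yl)-2,6-dimethoxyphenol
Conditions: BF3·OEt2 (cat.), CH2Cl2, 0 °C to rt
Reagents that add atoms: none
Why: Lewis acid-catalysed dithioacetalisation of an aromatic aldehyde; the free phenol does not interfere, and the dithiane turns the formyl carbon, the future C7', into a latent carbanion.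

Step 2
Reactants: 3 4-(1,3-dithian-2-yl)-2,6-dimethoxyphenol
Product: 4 2-[3,5-dimethoxy-4-(triisopropylsilyloxy)phenyl]-1,3-dithiane
Conditions: TIPSCl, imidazole, DMF, rt to 40 °C
Reagents that add atoms: triisopropylsilyl chloride (TIPSCl), CC(C)[Si](Cl)(C(C)C)C(C)C
Why: Silylation of a phenol with a silyl chloride and imidazole; the triisopropylsilyl ether should withstand n-BuLi, Raney Ni, LiAlH4 and LiEt3BH and falls to fluoride together with the later C7 silyl ether.

Step 3
Reactants: 4 2-[3,5-dimethoxy-4-(triisopropylsilyloxy)phenyl]-1,3-dithiane; 5 (5R)-5-(l-menthyloxy)furan-2(5H)-one; 6 3,4,5-trimethoxybenzaldehyde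
Product: 10 (3S,4R,5R)-4-{2-[3,5-dimethoxy-4-(triisopropylsilyloxy)phenyl]-1,3-dithian-2-yl}-3-[(R)-hydroxy(3,4,5-trimethoxyphenyl)methyl]-5-(l-menthyloxy)dihydrofuran-2(3H)-one, via 2-lithio dithiane 7 (not isolated), via lithium lactone enolate 8 (not isolated), via lithium aldolate 9 (not isolated)
Conditions: n-BuLi, THF, −78 to −20 °C; 5, −78 °C; 6, −78 °C; AcOH, −78 °C
Reagents that add atoms: none
Why: n-BuLi removes the dithiane C2–H of 4 to give the sulfur-stabilised benzylic anion 7, a soft nucleophile that adds to the β-carbon of butenolide 5 (C7'–C8' bond) and not to the lactone carbonyl. The resulting lithium enolate 8 is trapped at −78 °C by aldehyde 6 (C8–C7 bond), and the lithium aldolate 9 is protonated cold with AcOH so that retro-aldol cleavage cannot set in on warming. The closest known reaction type is the tandem conjugate addition–aldol reaction of lithiated 2-aryl-1,3-dithianes with 5-alkoxyfuran-2(5H)-ones and aromatic aldehydes, as used for lignan lactones. No ring is closed; two C–C bonds and three stereocentres are formed. C8' is controlled by the acetal centre of 5: the anion enters the planar butenolide on the face opposite the menthyloxy group, which from the 5R acetal gives 4R. C8 is controlled by C8': the aldehyde approaches the enolate anti to the bulky dithianyl group and gives the 3,4-trans lactone (3S). C7 is controlled by the ring-locked enolate geometry, with the α-substituent trans to O–Li, so that a closed chair (Zimmerman–Traxler) transition state with the aryl group equatorial leads to the anti aldol (R at the carbinol). The step needs 1,4- over 1,2-addition and face selectivity at three centres; the delocalised anion, the single bulky acetal substituent next to the reacting carbon and the cyclic enolate should secure them, with C7 the least secure.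

Step 4
Reactants: 10 lactone carbinol from step 3
Product: 11 (3S,4R,5R)-3-[(R)-(tert-butyldimethylsilyloxy)(3,4,5-trimethoxyphenyl)methyl]-4-{2-[3,5-dimethoxy-4-(triisopropylsilyloxy)phenyl]-1,3-dithian-2-yl}-5-(l-menthyloxy)dihydrofuran-2(3H)-one
Conditions: TBSOTf, 2,6-lutidine, CH2Cl2, −78 to 0 °C
Reagents that add atoms: tert-butyldimethylsilyl trifluoromethanesulfonate (TBSOTf), CC(C)(C)[Si](C)(C)OS(=O)(=O)C(F)(F)F
Why: Silylation of a hindered secondary alcohol with a silyl triflate and a pyridine base that is too weak to start retro-aldol cleavage; the ether blocks retro-aldol, dehydration and later tetrahydrofuran formation and leaves all stereocentres untouched.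

Step 5
Reactants: 11 silyl ether dithiane lactone
Product: 12 (3S,4R,5R)-3-[(R)-(tert-butyldimethylsilyloxy)(3,4,5-trimethoxyphenyl)methyl]-4-[3,5-dimethoxy-4-(triisopropylsilyloxy)benzyl]-5-(l-menthyloxy)dihydrofuran-2(3H)-one
Conditions: Raney Ni (W-2), EtOH–THF, rt to 50 °C
Reagents that add atoms: none
Why: Raney Ni desulfurisation cleaves both C–S bonds and turns the dithiane carbon into the C7' methylene; the lactone, the acetal, both silyl ethers and the hindered benzylic C7–O bond are expected to survive at moderate temperature, and no stereocentre is touched.

Step 6
Reactants: 12 benzyl lactone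
Product: 13 (2R,3R)-2-[(R)-(tert-butyldimethylsilyloxy)(3,4,5-trimethoxyphenyl)methyl]-3-[3,5-dimethoxy-4-(triisopropylsilyloxy)benzyl]butane-1,4-diol
Conditions: LiAlH4, THF, 0 °C to rt; H2O
Reagents that add atoms: none
Why: Hydride reduction of a γ-alkoxy lactone: the carbonyl carbon is reduced to C9H2OH, the hemiacetal alkoxide released at C9' collapses to an aldehyde with loss of the menthyloxy group and is reduced in turn, so both future methyl carbons appear as primary alcohols; C8 and C8' are not epimerised because no enolisable carbonyl persists.

Step 7
Reactants: 13 diol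
Product: 14 bis(methanesulfonate) of diol 13
Conditions: MsCl, Et3N, CH2Cl2, −20 to 0 °C
Reagents that add atoms: methanesulfonyl chloride (MsCl), CS(Cl)(=O)=O
Why: Sulfonylation through sulfene is fast at low temperature, so the second hydroxyl should be mesylated before the monomesylate can cyclise to a tetrahydrofuran; the silyl ethers are inert.

Step 8
Reactants: 14 dimesylate
Product: 15 (1R,2S,3R)-1-(tert-butyldimethylsilyloxy)-4-[3,5-dimethoxy-4-(triisopropylsilyloxy)phenyl]-2,3-dimethyl-1-(3,4,5-trimethoxyphenyl)butane
Conditions: LiEt3BH, THF, 0 °C to rt
Reagents that add atoms: none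
Why: Hydride displacement of primary alkyl sulfonates (SN2 at carbon) converts both CH2OMs groups into the C9 and C9' methyls; LiEt3BH attacks carbon in preference to sulfur and leaves silyl and aryl ethers alone, and the stereocentres are not involved.

Step 9
Reactants: 15 bis-silyl ether
Product: 16 (1R,2S,3R)-4-(4-hydroxy-3,5-dimethoxyphenyl)-2,3-dimethyl-1-(3,4,5-trimethoxyphenyl)butan-1-ol
Conditions: Bu4NF, THF, rt to 45 °C, argon
Reagents that add atoms: none
Why: Fluoride cleavage of silyl ethers: the aryl triisopropylsilyl ether goes first and the hindered benzylic tert-butyldimethylsilyl ether on warming, with retention at C7 because only Si–O bonds break; air is excluded because the electron-rich phenolate is easily oxidised.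

Step 10
Reactants: 16 phenol alcohol
Product: 17 (1R,2S,3R)-4-(4-acetoxy-3,5-dimethoxyphenyl)-2,3-dimethyl-1-(3,4,5-trimethoxyphenyl)butyl acetate
Conditions: Ac2O, pyridine, DMAP (cat.), CH2Cl2, rt
Reagents that add atoms: acetic anhydride (Ac2O), CC(=O)OC(C)=O
Why: Nucleophile-catalysed acylation esterifies both the phenol and the hindered secondary benzylic alcohol; the reaction takes place at oxygen, so the C7 configuration is retained.

Step 11
Reactants: 17 diacetate
Product: 18 (1R,2S,3R)-4-(4-hydroxy-3,5-dimethoxyphenyl)-2,3-dimethyl-1-(3,4,5-trimethoxyphenyl)butyl acetate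
Conditions: pyrrolidine, CH2Cl2, 0 °C to rt
Reagents that add atoms: none
Why: Chemoselective aminolysis: an aryl acetate, with its phenolate leaving group, is cleaved by a secondary amine far faster than a hindered secondary alkyl acetate, so the phenol should be freed while the C7 acetate stays.

Step 12
Reactants: 18 phenol acetate
Product: 19 target: (7R,8S,9R)-2,3,4,3',5'-pentamethoxy-7,8-dimethyl-4'-oxo-6,7,8,9-tetrahydrospiro[benzo[7]annulene-5,1'-cyclohexa[2,5]dien]-9-yl acetate (lignan numbering 7R,8S,8'R)
Conditions: PhI(OCOCF3)2, CF3CH2OH, −40 °C
Reagents that add atoms: none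
Why: Dearomatising oxidative phenol coupling with a hypervalent iodine reagent: ligand exchange at iodine and loss of PhI give a phenoxonium-type species that is attacked at its para carbon C1' by C2 of ring A (seven-membered ring closure, para–ortho' C–C coupling), and loss of the C2 proton restores ring A. The poorly nucleophilic fluoroalcohol stabilises the cation without capturing it, the two ortho carbons of ring A are equivalent, the acetate is a non-participating spectator, and the low temperature should hold back acid-induced aryl migration; no stereocentre is formed because ring C is symmetric.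

## Compound list

1 | syringaldehyde (4-hydroxy-3,5-dimethoxybenzaldehyde) | COc1cc(C=O)cc(OC)c1O | starting material
2 | propane-1,3-dithiol | SCCCS | starting material
3 | 4-(1,3-dithian-2-yl)-2,6-dimethoxyphenol | COc1cc(cc(OC)c1O)C1SCCCS1 | intermediate
4 | 2-[3,5-dimethoxy-4-(triisopropylsilyloxy)phenyl]-1,3-dithiane | COc1cc(cc(OC)c1O[Si](C(C)C)(C(C)C)C(C)C)C1SCCCS1 | intermediate
5 | (5R)-5-[(1R,2S,5R)-menthyloxy]furan-2(5H)-one | O=C1C=C[C@H](O[C@@H]2C[C@H](C)CC[C@H]2C(C)C)O1 | starting material
6 | 3,4,5-trimethoxybenzaldehyde | COc1cc(C=O)cc(OC)c1OC | starting material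
7 | 2-lithio-2-[3,5-dimethoxy-4-(triisopropylsilyloxy)phenyl]-1,3-dithiane (not isolated) | COc1cc(cc(OC)c1O[Si](C(C)C)(C(C)C)C(C)C)C1([Li])SCCCS1 | intermediate
8 | lithium enolate of the (4R,5R)-4-(2-aryl-1,3-dithian-2-yl)-5-(l-menthyloxy) lactone (not isolated) | COc1cc(cc(OC)c1O[Si](C(C)C)(C(C)C)C(C)C)C1(SCCCS1)[C@H]1[C@H](O[C@@H]2C[C@H](C)CC[C@H]2C(C)C)OC(O[Li])=C1 | intermediate
9 | lithium alkoxide of carbinol 10 (not isolated) | COc1cc(cc(OC)c1O[Si](C(C)C)(C(C)C)C(C)C)C1(SCCCS1)[C@H]1[C@H](O[C@@H]2C[C@H](C)CC[C@H]2C(C)C)OC(=O)[C@@H]1[C@@H](O[Li])c1cc(OC)c(OC)c(OC)c1 | intermediate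
10 | (3S,4R,5R)-4-{2-[3,5-dimethoxy-4-(triisopropylsilyloxy)phenyl]-1,3-dithian-2-yl}-3-[(R)-hydroxy(3,4,5-trimethoxyphenyl)methyl]-5-(l-menthyloxy)dihydrofuran-2(3H)-one | COc1cc(cc(OC)c1O[Si](C(C)C)(C(C)C)C(C)C)C1(SCCCS1)[C@H]1[C@H](O[C@@H]2C[C@H](C)CC[C@H]2C(C)C)OC(=O)[C@@H]1[C@@H](O)c1cc(OC)c(OC)c(OC)c1 | intermediate
11 | C7 tert-butyldimethylsilyl ether of 10 | COc1cc(cc(OC)c1O[Si](C(C)C)(C(C)C)C(C)C)C1(SCCCS1)[C@H]1[C@H](O[C@@H]2C[C@H](C)CC[C@H]2C(C)C)OC(=O)[C@@H]1[C@@H](O[Si](C)(C)C(C)(C)C)c1cc(OC)c(OC)c(OC)c1 | intermediate
12 | (3S,4R,5R)-3-[(R)-(tert-butyldimethylsilyloxy)(3,4,5-trimethoxyphenyl)methyl]-4-[3,5-dimethoxy-4-(triisopropylsilyloxy)benzyl]-5-(l-menthyloxy)dihydrofuran-2(3H)-one | COc1cc(cc(OC)c1O[Si](C(C)C)(C(C)C)C(C)C)C[C@H]1[C@H](O[C@@H]2C[C@H](C)CC[C@H]2C(C)C)OC(=O)[C@@H]1[C@@H](O[Si](C)(C)C(C)(C)C)c1cc(OC)c(OC)c(OC)c1 | intermediate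
13 | (2R,3R)-2-[(R)-(tert-butyldimethylsilyloxy)(3,4,5-trimethoxyphenyl)methyl]-3-[3,5-dimethoxy-4-(triisopropylsilyloxy)benzyl]butane-1,4-diol | COc1cc(cc(OC)c1O[Si](C(C)C)(C(C)C)C(C)C)C[C@@H](CO)[C@H](CO)[C@@H](O[Si](C)(C)C(C)(C)C)c1cc(OC)c(OC)c(OC)c1 | intermediate
14 | bis(methanesulfonate) of diol 13 | COc1cc(cc(OC)c1O[Si](C(C)C)(C(C)C)C(C)C)C[C@@H](COS(C)(=O)=O)[C@H](COS(C)(=O)=O)[C@@H](O[Si](C)(C)C(C)(C)C)c1cc(OC)c(OC)c(OC)c1 | intermediate
15 | (1R,2S,3R)-1-(tert-butyldimethylsilyloxy)-4-[3,5-dimethoxy-4-(triisopropylsilyloxy)phenyl]-2,3-dimethyl-1-(3,4,5-trimethoxyphenyl)butane | COc1cc(cc(OC)c1O[Si](C(C)C)(C(C)C)C(C)C)C[C@@H](C)[C@H](C)[C@@H](O[Si](C)(C)C(C)(C)C)c1cc(OC)c(OC)c(OC)c1 | intermediate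
16 | (1R,2S,3R)-4-(4-hydroxy-3,5-dimethoxyphenyl)-2,3-dimethyl-1-(3,4,5-trimethoxyphenyl)butan-1-ol | COc1cc(cc(OC)c1O)C[C@@H](C)[C@H](C)[C@@H](O)c1cc(OC)c(OC)c(OC)c1 | intermediate
17 | (1R,2S,3R)-4-(4-acetoxy-3,5-dimethoxyphenyl)-2,3-dimethyl-1-(3,4,5-trimethoxyphenyl)butyl acetate | COc1cc(cc(OC)c1OC(C)=O)C[C@@H](C)[C@H](C)[C@@H](OC(C)=O)c1cc(OC)c(OC)c(OC)c1 | intermediate
18 | (1R,2S,3R)-4-(4-hydroxy-3,5-dimethoxyphenyl)-2,3-dimethyl-1-(3,4,5-trimethoxyphenyl)butyl acetate | COc1cc(cc(OC)c1O)C[C@@H](C)[C@H](C)[C@@H](OC(C)=O)c1cc(OC)c(OC)c(OC)c1 | intermediate
19 | (7R,8S,9R)-2,3,4,3',5'-pentamethoxy-7,8-dimethyl-4'-oxo-6,7,8,9-tetrahydrospiro[benzo[7]annulene-5,1'-cyclohexa[2,5]dien]-9-yl acetate | COC1=CC2(C=C(OC)C1=O)C[C@@H](C)[C@H](C)[C@@H](OC(C)=O)c1cc(OC)c(OC)c(OC)c12 | target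

## Step count and risks

Total: 12 steps. Longest linear sequence: 12 steps, from 1 to 19; 5 and 6 enter at step 3 as purchased compounds.

**Step 3 (key step).** The likely failure is poor facial selectivity in the aldol part, so that the carbinol centre C7 forms as a mixture; lithium aldol reactions of lactone enolates with aromatic aldehydes are only moderately selective. Retro-aldol loss during quenching is a second risk. The fallback separates the two bond formations. It sets out from 4 and 5: anion 7 is added to 5 as before and the enolate is protonated cold to give the conjugate adduct F1. F1 is converted with (c-C6H11)2BOTf and Et3N in CH2Cl2 at −78 °C into its boron enolate and treated with 6. The shorter B–O bonds give a tighter chair transition state, which with the ring-fixed enolate geometry favours the anti aldol. A non-oxidative buffered work-up is used because of the sulfur atoms. The path rejoins the route at 10.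

**Step 12.** The phenoxonium-type intermediate may be diverted before ring A reaches C1', by loss of a C7' proton towards a quinone methide or by capture by solvent. The product may also undergo acid-induced aryl migration, and the benzylic acetate may ionise or take part under the acidic, oxidising conditions. The fallback changes the order of events so that the acetate is absent during the oxidation. It sets out from 15. Selective cleavage of the aryl silyl ether (Bu4NF, one equivalent, THF, −20 °C) gives the phenol silyl ether F2. Oxidation of F2 with PhI(OCOCF3)2 in CF3CH2OH gives the spirodienone silyl ether F3, which is the same compound as A2. HF·pyridine then frees the spirodienone alcohol F4, and acetylation (Ac2O, pyridine, DMAP) rejoins the route at 19. Ring A is more nucleophilic without the electron-withdrawing acyloxy group at C7, and the bulky silyl ether neither ionises nor participates. The price is two more steps, and the quinone methide channel is not removed.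

**Step 5.** Over-reduction on the nickel surface, with hydrogenolysis of the benzylic C7–O bond of the electron-rich ring A, or stalling at the congested dithiane, is possible. The fallback replaces surface hydrogenolysis by a homogeneous radical chain: Bu3SnH with AIBN in toluene at reflux cleaves both C–S bonds through thiyl-stabilised benzylic radicals and cannot break C–O bonds. It sets out from 11 and returns at 12; no new compound is made on this path (F0).

**Step 8.** Hydride may attack sulfur instead of carbon at the β-branched mesylates, releasing an alkoxide that closes a tetrahydrofuran onto the neighbouring sulfonate; displacement at these hindered primary carbons may also be slow. The fallback changes the mechanism of C–O to C–H conversion. It sets out from 14: Finkelstein exchange (NaI, butanone, reflux) gives the diiodide F5, and radical dehalogenation of F5 (Bu3SnH, AIBN, toluene, 80 °C) returns to the route at 15.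

## Further compounds

F1 | step 3 | (4R,5R)-4-{2-[3,5-dimethoxy-4-(triisopropylsilyloxy)phenyl]-1,3-dithian-2-yl}-5-(l-menthyloxy)dihydrofuran-2(3H)-one | COc1cc(cc(OC)c1O[Si](C(C)C)(C(C)C)C(C)C)C1(SCCCS1)[C@H]1[C@H](O[C@@H]2C[C@H](C)CC[C@H]2C(C)C)OC(=O)C1
F2 | step 12 | 4-[(2R,3S,4R)-4-(tert-butyldimethylsilyloxy)-2,3-dimethyl-4-(3,4,5-trimethoxyphenyl)butyl]-2,6-dimethoxyphenol | COc1cc(cc(OC)c1O)C[C@@H](C)[C@H](C)[C@@H](O[Si](C)(C)C(C)(C)C)c1cc(OC)c(OC)c(OC)c1
F3 | step 12 | spirodienone with C7 tert-butyldimethylsilyl ether (7R,8S,8'R) | COC1=CC2(C=C(OC)C1=O)C[C@@H](C)[C@H](C)[C@@H](O[Si](C)(C)C(C)(C)C)c1cc(OC)c(OC)c(OC)c12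
F4 | step 12 | spirodienone with free C7 hydroxyl (7R,8S,8'R) | COC1=CC2(C=C(OC)C1=O)C[C@@H](C)[C@H](C)[C@@H](O)c1cc(OC)c(OC)c(OC)c12
F0 | step 5 | none | none
F5 | step 8 | diiodide corresponding to dimesylate 14 | COc1cc(cc(OC)c1O[Si](C(C)C)(C(C)C)C(C)C)C[C@@H](CI)[C@H](CI)[C@@H](O[Si](C)(C)C(C)(C)C)c1cc(OC)c(OC)c(OC)c1
A1 | alternative 1 | biaryl phenol with C7 silyl ether and primary C7' mesylate | CS(=O)(=O)OC[C@@H](C)[C@H](C)[C@@H](O[Si](C)(C)C(C)(C)C)c1cc(OC)c(OC)c(OC)c1-c1cc(OC)c(O)c(OC)c1
A2 | alternative 1 | spirodienone with C7 tert-butyldimethylsilyl ether | COC1=CC2(C=C(OC)C1=O)C[C@@H](C)[C@H](C)[C@@H](O[Si](C)(C)C(C)(C)C)c1cc(OC)c(OC)c(OC)c12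
A3 | alternative 2 | racemic trimethylsiloxycyclopropane of the spiro-tetralone | COC1=CC2(C=C(OC)C1=O)CC1(C)CC1(O[Si](C)(C)C)c1cc(OC)c(OC)c(OC)c12
A4 | alternative 2 | achiral spiro benzocycloheptenone with β-methyl group | COC1=CC2(C=C(OC)C1=O)CC(C)=CC(=O)c1cc(OC)c(OC)c(OC)c12
A5 | alternative 3 | 1-iodo-2,3,4-trimethoxybenzene | COc1ccc(I)c(OC)c1OC
A6 | alternative 3 | (2S,3R)-4-[4-(tert-butyldimethylsilyloxy)-3,5-dimethoxyphenyl]-2,3-dimethylbutanoic pivalic anhydride | CC(C)(C)C(=O)OC(=O)[C@@H](C)[C@H](C)Cc1cc(OC)c(O[Si](C)(C)C(C)(C)C)c(OC)c1
A7 | alternative 3 | spirodienone C7 ketone (8S,8'R) | COC1=CC2(C=C(OC)C1=O)C[C@@H](C)[C@H](C)C(=O)c1cc(OC)c(OC)c(OC)c12
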